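**Strategy.** The route rests on disconnecting the aryl ether bond O1–C8a of the pyranone ring (ring C). C8a lies ortho to the C4 ketone, so a fluoride there is activated for displacement by the C2 alkoxide. In one operation this closes ring C without touching any bond at C2, so the configuration of an (S)-aldol passes unchanged into the (2S)-flavanone. The precursor is an (S)-β-hydroxy ketone whose hexasubstituted aryl ring carries F, both prenyl groups, OMe and a MOM-protected phenol. The 4'-phenol is also a MOM ether, inert to the alkoxide and to the fluoride released, so one acidic step unmasks both phenols at the end.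

Key step: step 8

Remark: the carbinol centre of the masked acetyl group in 5, 8 and 10 is racemic and is erased in step 5; (+)-Ipc2BCl means the reagent derived from (−)-α-pinene.

**Step 1**
Reactants: 1 3-fluoro-5-methoxyphenol
Product: 2 1-fluoro-3-methoxy-5-(methoxymethoxy)benzene
Conditions: MOMCl, i-Pr2NEt, CH2Cl2, 0 °C → rt
Reagents that add atoms: chloromethyl methyl ether (MOMCl), COCCl
Why: Williamson-type O-alkylation gives a MOM ether that serves as ortho-directing group in the metalations and as a base-stable mask of the C5 phenol.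

**Step 2**
Reactants: 2 1-fluoro-3-methoxy-5-(methoxymethoxy)benzene; 3 acetaldehyde
Product: 5 1-[2-fluoro-4-methoxy-6-(methoxymethoxy)phenyl]ethan-1-ol (racemic), via aryllithium 4 (not isolated)
Conditions: n-BuLi, THF, −78 °C; MeCHO, −78 °C; then H2O
Reagents that add atoms: none
Why: Directed ortho-metalation should take place at the C–H flanked by fluorine (strongest acidifier) and the MOM ether (strongest lithium-coordinating group), and addition of the aryllithium to acetaldehyde gives a secondary carbinol that is a lithiation-proof precursor of the acetyl group, its new stereocentre being formed racemic and removed in step 5.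

**Step 3**
Reactants: 5 1-[2-fluoro-4-methoxy-6-(methoxymethoxy)phenyl]ethan-1-ol; 6 prenyl bromide (1-bromo-3-methylbut-2-ene)
Product: 8 1-[2-fluoro-4-methoxy-6-(methoxymethoxy)-3-(3-methylbut-2-en-1-yl)phenyl]ethan-1-ol (racemic), via dilithio species 7 (not isolated)
Conditions: s-BuLi (2.2 equiv), TMEDA, THF, −78 °C; CuBr·SMe2 (10 mol %), prenyl bromide, −78 → −20 °C; then H2O
Reagents that add atoms: none
Why: The first equivalent of base forms the lithium alkoxide, the second performs directed ortho-metalation at the C–H between F and OMe (kept at −78 °C so the ortho-fluoroaryllithium does not lose LiF), and copper-catalysed SN2 allylation gives the linear prenyl group; any product of metalation at the other free position converges on compound 10 in step 4.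

**Step 4**
Reactants: 8 1-[2-fluoro-4-methoxy-6-(methoxymethoxy)-3-(3-methylbut-2-en-1-yl)phenyl]ethan-1-ol; 6 prenyl bromide
Product: 10 1-[2-fluoro-4-methoxy-6-(methoxymethoxy)-3,5-bis(3-methylbut-2-en-1-yl)phenyl]ethan-1-ol (racemic), via dilithio species 9 (not isolated)
Conditions: s-BuLi (2.3 equiv), TMEDA, THF, −78 °C; CuBr·SMe2 (10 mol %), prenyl bromide, −78 → 0 °C; then H2O
Reagents that add atoms: none
Why: The only ring C–H left lies between OMe and OMOM, so doubly coordination-assisted ortho-metalation at −78 °C should be faster than deprotonation of the benzylic–allylic CH2 of the first prenyl group, and copper-catalysed allylation completes the hexasubstituted ring.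

**Step 5**
Reactants: 10 1-[2-fluoro-4-methoxy-6-(methoxymethoxy)-3,5-bis(3-methylbut-2-en-1-yl)phenyl]ethan-1-ol
Product: 11 1-[2-fluoro-4-methoxy-6-(methoxymethoxy)-3,5-bis(3-methylbut-2-en-1-yl)phenyl]ethan-1-one
Conditions: IBX, DMSO–THF, rt
Reagents that add atoms: none
Why: IBX oxidation of the secondary benzylic alcohol runs under neutral conditions that should leave the MOM acetal, the aryl fluoride and the trisubstituted alkenes untouched, and it removes the racemic carbinol centre.

**Step 6**
Reactants: 12 4-hydroxybenzaldehyde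
Product: 13 4-(methoxymethoxy)benzaldehyde
Conditions: MOMCl, i-Pr2NEt, CH2Cl2, 0 °C → rt
Reagents that add atoms: chloromethyl methyl ether (MOMCl), COCCl
Why: Williamson-type O-alkylation gives a MOM ether that is stable to the boron enolate, to alkoxide and to fluoride, and that is cleaved under the same conditions as the C5 MOM ether.

**Step 7**
Reactants: 11 1-[2-fluoro-4-methoxy-6-(methoxymethoxy)-3,5-bis(3-methylbut-2-en-1-yl)phenyl]ethan-1-one; 13 4-(methoxymethoxy)benzaldehyde
Product: 15 (3S)-1-[2-fluoro-4-methoxy-6-(methoxymethoxy)-3,5-bis(3-methylbut-2-en-1-yl)phenyl]-3-hydroxy-3-[4-(methoxymethoxy)phenyl]propan-1-one, via boron enolate 14 (not isolated)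
Conditions: (+)-Ipc2BCl, Et3N, Et2O, 0 °C; 13, −78 → −20 °C; then pH 7 buffer, MeOH, 30% H2O2, 0 °C
Reagents that add atoms: none
Why: Ipc2BCl-mediated boron aldol addition of a methyl ketone, in which the enol diisopinocampheylborinate adds to the aldehyde through a cyclic boron-bound transition state and the Ipc ligands differentiate the aldehyde faces (reagent control), (+)-Ipc2BCl being the antipode expected to direct attack to the Si face and so set the (S) carbinol, while buffered peroxide work-up cleaves the B–O bond without touching the prenyl alkenes.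

**Step 8**
Reactants: 15 (3S)-1-[2-fluoro-4-methoxy-6-(methoxymethoxy)-3,5-bis(3-methylbut-2-en-1-yl)phenyl]-3-hydroxy-3-[4-(methoxymethoxy)phenyl]propan-1-one
Product: 18 (2S)-7-methoxy-5-(methoxymethoxy)-2-[4-(methoxymethoxy)phenyl]-6,8-bis(3-methylbut-2-en-1-yl)-2,3-dihydro-4H-chromen-4-one, via sodium alkoxide 16 (not isolated), via Meisenheimer adduct 17 (not isolated)
Conditions: NaHMDS (1.0 equiv), THF, −78 → 0 °C; pH 7 buffer
Reagents that add atoms: none
Why: NaHMDS deprotonates the carbinol to sodium alkoxide 16, whose oxygen adds to C8a, the fluorine-bearing ring carbon ortho to the C4 ketone, giving the ketone-stabilised Meisenheimer adduct 17, from which fluoride departs to form O1–C8a. The closest known reaction type is the intramolecular SNAr etherification of 2-fluoroaryl β-hydroxy ketones to 2-substituted chroman-4-ones. The pyranone ring closes as a six-membered ring by addition–elimination at an sp2 carbon, formally 6-endo-trig with respect to the C8a=C4a–C4=O unit that takes up the charge. No stereocentre is created: only the O–H bond of the carbinol is broken and the C2–O bond never, so the (S) configuration set in step 7 becomes (2S) with retention. The step needs ring closure to outrun retro-aldol cleavage and E1cB dehydration of the aldolate and needs the product not to reopen by β-elimination; the short six-membered tether, the low temperature, the position of both ring oxygen substituents meta to C8a (no resonance deactivation of the reacting carbon) and the use of exactly one equivalent of base, which is consumed as sodium fluoride precipitates, are what should secure this.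

**Step 9**
Reactants: 18 (2S)-7-methoxy-5-(methoxymethoxy)-2-[4-(methoxymethoxy)phenyl]-6,8-bis(3-methylbut-2-en-1-yl)-2,3-dihydro-4H-chromen-4-one
Product: 19 (2S)-5-hydroxy-2-(4-hydroxyphenyl)-7-methoxy-6,8-bis(3-methylbut-2-en-1-yl)-2,3-dihydro-4H-chromen-4-one (CNP0121058.1)
Conditions: 3 M aq. HCl, MeOH, 45 °C
Reagents that add atoms: none
Why: Acid-catalysed acetal exchange with methanol removes both MOM groups (the peri C5 ether first), and dilute acid at moderate temperature is chosen so that the 6-prenyl group should not cyclise onto the freed 5-OH and the C2–O1 bond, hence the (2S) centre, stays intact.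

**Compound list**
1 | 3-fluoro-5-methoxyphenol | COc1cc(O)cc(F)c1 | starting material
2 | 1-fluoro-3-methoxy-5-(methoxymethoxy)benzene | COCOc1cc(F)cc(OC)c1 | intermediate
3 | acetaldehyde | CC=O | starting material
4 | [2-fluoro-4-methoxy-6-(methoxymethoxy)phenyl]lithium | [Li]c1c(F)cc(OC)cc1OCOC | intermediate
5 | 1-[2-fluoro-4-methoxy-6-(methoxymethoxy)phenyl]ethan-1-ol (racemic) | CC(O)c1c(F)cc(OC)cc1OCOC | intermediate
6 | prenyl bromide (1-bromo-3-methylbut-2-ene) | CC(C)=CCBr | starting material
7 | lithium 1-[2-fluoro-3-lithio-4-methoxy-6-(methoxymethoxy)phenyl]ethan-1-olate (racemic) | CC(O[Li])c1c(F)c([Li])c(OC)cc1OCOC | intermediate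
8 | 1-[2-fluoro-4-methoxy-6-(methoxymethoxy)-3-(3-methylbut-2-en-1-yl)phenyl]ethan-1-ol (racemic) | CC(O)c1c(F)c(CC=C(C)C)c(OC)cc1OCOC | intermediate
9 | lithium 1-[2-fluoro-5-lithio-4-methoxy-6-(methoxymethoxy)-3-(3-methylbut-2-en-1-yl)phenyl]ethan-1-olate (racemic) | CC(O[Li])c1c(F)c(CC=C(C)C)c(OC)c([Li])c1OCOC | intermediate
10 | 1-[2-fluoro-4-methoxy-6-(methoxymethoxy)-3,5-bis(3-methylbut-2-en-1-yl)phenyl]ethan-1-ol (racemic) | CC(O)c1c(F)c(CC=C(C)C)c(OC)c(CC=C(C)C)c1OCOC | intermediate
11 | 1-[2-fluoro-4-methoxy-6-(methoxymethoxy)-3,5-bis(3-methylbut-2-en-1-yl)phenyl]ethan-1-one | CC(=O)c1c(F)c(CC=C(C)C)c(OC)c(CC=C(C)C)c1OCOC | intermediate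
12 | 4-hydroxybenzaldehyde | O=Cc1ccc(O)cc1 | starting material
13 | 4-(methoxymethoxy)benzaldehyde | COCOc1ccc(C=O)cc1 | intermediate
14 | 1-[2-fluoro-4-methoxy-6-(methoxymethoxy)-3,5-bis(3-methylbut-2-en-1-yl)phenyl]ethenyl (+)-diisopinocampheylborinate | C=C(OB([C@H]1C[C@H]2C[C@@H]([C@@H]1C)C2(C)C)[C@H]1C[C@H]2C[C@@H]([C@@H]1C)C2(C)C)c1c(F)c(CC=C(C)C)c(OC)c(CC=C(C)C)c1OCOC | intermediate
15 | (3S)-1-[2-fluoro-4-methoxy-6-(methoxymethoxy)-3,5-bis(3-methylbut-2-en-1-yl)phenyl]-3-hydroxy-3-[4-(methoxymethoxy)phenyl]propan-1-one | O[C@H](c1ccc(OCOC)cc1)CC(=O)c1c(F)c(CC=C(C)C)c(OC)c(CC=C(C)C)c1OCOC | intermediate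
16 | sodium alkoxide of 15 (3S) | [Na+].[O-][C@H](c1ccc(OCOC)cc1)CC(=O)c1c(F)c(CC=C(C)C)c(OC)c(CC=C(C)C)c1OCOC | intermediate
17 | sodium (2S)-8a-fluoro-7-methoxy-5-(methoxymethoxy)-2-[4-(methoxymethoxy)phenyl]-6,8-bis(3-methylbut-2-en-1-yl)-2,3-dihydro-8aH-chromen-4-olate (Meisenheimer adduct; C8a configuration undefined) | [Na+].[O-]C1=C2C(OCOC)=C(CC=C(C)C)C(OC)=C(CC=C(C)C)C2(F)O[C@H](c2ccc(OCOC)cc2)C1 | intermediate
18 | (2S)-7-methoxy-5-(methoxymethoxy)-2-[4-(methoxymethoxy)phenyl]-6,8-bis(3-methylbut-2-en-1-yl)-2,3-dihydro-4H-chromen-4-one | COc1c(CC=C(C)C)c(OCOC)c2c(c1CC=C(C)C)O[C@H](c1ccc(OCOC)cc1)CC2=O | intermediate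
19 | (2S)-5-hydroxy-2-(4-hydroxyphenyl)-7-methoxy-6,8-bis(3-methylbut-2-en-1-yl)-2,3-dihydro-4H-chromen-4-one | COc1c(CC=C(C)C)c(O)c2c(c1CC=C(C)C)O[C@H](c1ccc(O)cc1)CC2=O | target

**Totals.** Total steps: 9. Longest linear sequence: 8 (steps 1–5, 7, 8, 9 from compound 1).

**Steps most likely to fail**

1. Step 8. The sodium aldolate may fragment by retro-aldol cleavage or lose water by E1cB elimination faster than it closes the ring, or the flavanone may reopen under base and lose configuration at C2. The fallback keeps fluoride displacement for O1–C8a but creates C2 only after the ring is closed. It sets out from ketone 11.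
   - Claisen formylation with ethyl formate (NaH, THF) should give (2Z)-1-[2-fluoro-4-methoxy-6-(methoxymethoxy)-3,5-bis(3-methylbut-2-en-1-yl)phenyl]-3-hydroxyprop-2-en-1-one F1.
   - Warming F1 with K2CO3 in DMF lets the enolate oxygen displace the fluoride to give 7-methoxy-5-(methoxymethoxy)-6,8-bis(3-methylbut-2-en-1-yl)-4H-chromen-4-one F2; no aldolate and no stereocentre is exposed.
   - Rh-catalysed asymmetric 1,4-addition of commercial 4-(methoxymethoxy)phenylboronic acid (OB(O)c1ccc(OCOC)cc1; chiral diene or bisphosphine ligand, antipode chosen for the 2S product, near-neutral aqueous dioxane) then forms the C2–aryl bond and comes back to the route at flavanone 18.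

2. Step 7. Facial discrimination by the boron enolate of a hindered, twisted aryl methyl ketone may be insufficient, or of the opposite sense, so that the aldol is not enantiopure enough. The fallback sets out from ketone 11 and aldehyde 13.
   - Claisen–Schmidt condensation (KOH, EtOH, rt) gives (2E)-1-[2-fluoro-4-methoxy-6-(methoxymethoxy)-3,5-bis(3-methylbut-2-en-1-yl)phenyl]-3-[4-(methoxymethoxy)phenyl]prop-2-en-1-one F3.
   - Copper-catalysed enantioselective β-borylation (CuCl, NaOt-Bu, Josiphos-type ligand of the antipode giving S, B2pin2, MeOH, THF) gives (3S)-1-[2-fluoro-4-methoxy-6-(methoxymethoxy)-3,5-bis(3-methylbut-2-en-1-yl)phenyl]-3-[4-(methoxymethoxy)phenyl]-3-(4,4,5,5-tetramethyl-1,3,2-dioxaborolan-2-yl)propan-1-one F4.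
   - Oxidation with NaBO3 in THF–water replaces boron by hydroxyl with retention and comes back to the route at aldol 15.

3. Step 2. Metalation may occur at another ring position (between OMe and OMOM, or between F and OMe), which would put the acetyl precursor on the wrong carbon; the site should be checked on 5 through the H–F coupling pattern. The fallback fixes the position by electrophilic substitution instead and sets out from phenol 1.
   - Friedel–Crafts acylation with Fries rearrangement (Ac2O, BF3·OEt2, 80 °C), directed ortho to OH and para to OMe and held there by the boron chelate, gives 1-(2-fluoro-6-hydroxy-4-methoxyphenyl)ethan-1-one F5.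
   - MOMCl and i-Pr2NEt give 1-[2-fluoro-4-methoxy-6-(methoxymethoxy)phenyl]ethan-1-one F6.
   - NaBH4 in MeOH reduces the ketone and comes back to the route at carbinol 5.

**Further compounds**
F1 | step 8 | (2Z)-1-[2-fluoro-4-methoxy-6-(methoxymethoxy)-3,5-bis(3-methylbut-2-en-1-yl)phenyl]-3-hydroxyprop-2-en-1-one | O/C=C\C(=O)c1c(F)c(CC=C(C)C)c(OC)c(CC=C(C)C)c1OCOC
F2 | step 8 | 7-methoxy-5-(methoxymethoxy)-6,8-bis(3-methylbut-2-en-1-yl)-4H-chromen-4-one | COc1c(CC=C(C)C)c(OCOC)c2c(=O)ccoc2c1CC=C(C)C
F3 | step 7 | (2E)-1-[2-fluoro-4-methoxy-6-(methoxymethoxy)-3,5-bis(3-methylbut-2-en-1-yl)phenyl]-3-[4-(methoxymethoxy)phenyl]prop-2-en-1-one | O=C(/C=C/c1ccc(OCOC)cc1)c1c(F)c(CC=C(C)C)c(OC)c(CC=C(C)C)c1OCOC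
F4 | step 7 | (3S)-1-[2-fluoro-4-methoxy-6-(methoxymethoxy)-3,5-bis(3-methylbut-2-en-1-yl)phenyl]-3-[4-(methoxymethoxy)phenyl]-3-(4,4,5,5-tetramethyl-1,3,2-dioxaborolan-2-yl)propan-1-one | CC1(C)OB(OC1(C)C)[C@H](c1ccc(OCOC)cc1)CC(=O)c1c(F)c(CC=C(C)C)c(OC)c(CC=C(C)C)c1OCOC
F5 | step 2 | 1-(2-fluoro-6-hydroxy-4-methoxyphenyl)ethan-1-one | CC(=O)c1c(O)cc(OC)cc1F
F6 | step 2 | 1-[2-fluoro-4-methoxy-6-(methoxymethoxy)phenyl]ethan-1-one | CC(=O)c1c(F)cc(OC)cc1OCOC
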